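**Plan**

Numbering: furan-2(5H)-one ring O1, C2(=O), C3H, C4, C5H2. The side chain runs from C1′(OH) to C17′, with CH2OH on C4′.
Cuts: O–Si (last step); C3=C4 together with O1–C2 (C2 and C3 both come from Ph3P=C=C=O); C1′–C2′ (azaenolate plus allylic bromide); C4′–C5′ (B-alkyl Suzuki); C5′–C6′ (Wittig methylenation of farnesal, saturated later by hydroboration).
Enabling feature: ring atoms C5 and C4 plus side-chain C1′ form an O–CH2–C–CH–O array, which is a dihydroxyacetone unit. With C4 as a ketone, the C5 hydroxyl can carry a C2–C3 ylide that reaches C4 only through a five-membered ring.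
Forward order: vinyl iodide + homofarnesyl borane → C20 allylic bromide → alkylation of a dihydroxyacetone hydrazone → keto diol → butenolide (the only ring, closed in the penultimate step) → desilylation.
Stereochemistry: C1′ (R) comes from the RAMP-hydrazone alkylation. The C3′=C4′ geometry comes from hydroxyl-directed trans-hydroalumination/iodination followed by a stereoretentive coupling. The C7′ and C11′ alkenes come from (2E,6E)-farnesol.

Key step: step 11

**Step 1**
Reactants: 1 but-2-yne-1,4-diol
Product: 2 4-(tert-butyldiphenylsilyloxy)but-2-yn-1-ol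
Conditions: NaH (1 equiv), THF, 0 °C; TBDPSCl (1 equiv, diol in threefold excess), 0 °C → rt
Reagents that add atoms: tert-butyl(chloro)diphenylsilane, CC(C)(C)[Si](Cl)(c1ccccc1)c1ccccc1
Why: O-silylation of a symmetrical diol through its sparingly soluble monosodium alkoxide, with the diol in excess, should stop at the mono ether.

**Step 2**
Reactants: 2 4-(tert-butyldiphenylsilyloxy)but-2-yn-1-ol
Product: 4 (Z)-4-(tert-butyldiphenylsilyloxy)-3-iodobut-2-en-1-ol, via cyclic alkenylalanate 3 (not isolated)
Conditions: Red-Al, THF, 0 °C; then I2, THF, −78 → 0 °C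
Reagents that add atoms: iodine, II; Red-Al, [Na+].COCCO[AlH2-]OCCOC (its Na, Al and alkoxide ligands stand in 3 only)
Why: Hydroxyl-directed trans-hydroalumination of a propargylic alcohol puts aluminium on the distal alkyne carbon inside a five-membered alanate, iodinolysis with retention fixes the Z vinyl iodide, and working at or below 0 °C should hold back β-elimination of the silyloxide.

**Step 3**
Reactants: 5 (2E,6E)-farnesol
Product: 6 (2E,6E)-farnesal
Conditions: TEMPO (10 mol %), PhI(OAc)2, CH2Cl2, rt
Reagents that add atoms: none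
Why: The TEMPO/PhI(OAc)2 oxidation of a primary allylic alcohol stops at the enal under nearly neutral conditions and should leave the 2E geometry untouched.

**Step 4**
Reactants: 6 (2E,6E)-farnesal
Product: 7 (3E,7E)-4,8,12-trimethyltrideca-1,3,7,11-tetraene
Conditions: Ph3PCH3Br, n-BuLi, THF, 0 °C → rt
Reagents that add atoms: methyltriphenylphosphonium bromide, C[P+](c1ccccc1)(c1ccccc1)c1ccccc1.[Br-]
Why: Wittig methylenation of an enal with the non-stabilised ylide is a clean 1,2-process and gives the terminal 1,3-diene without touching the other alkenes.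

**Step 5**
Reactants: 7 (3E,7E)-4,8,12-trimethyltrideca-1,3,7,11-tetraene; 4 (Z)-4-(tert-butyldiphenylsilyloxy)-3-iodobut-2-en-1-ol
Product: 9 (2E,6E,10E)-3-[(tert-butyldiphenylsilyloxy)methyl]-7,11,15-trimethylhexadeca-2,6,10,14-tetraen-1-ol, via B-homofarnesyl-9-BBN 8 (not isolated)
Conditions: 9-BBN, THF, 0 °C → rt; then 4, PdCl2(dppf) (5 mol %), AsPh3, Cs2CO3, DMF/H2O, rt
Reagents that add atoms: 9-borabicyclo[3.3.1]nonane, [H]B1C2CCCC1CCC2 (its boron cage stands in 8 only)
Why: 9-BBN adds anti-Markovnikov to the only monosubstituted alkene of 7, and the B-alkyl Suzuki–Miyaura coupling replaces iodine with retention, so the homofarnesyl chain ends up cis to CH2OH.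

**Step 6**
Reactants: 9 (2E,6E,10E)-3-[(tert-butyldiphenylsilyloxy)methyl]-7,11,15-trimethylhexadeca-2,6,10,14-tetraen-1-ol
Product: 10 (2E,6E,10E)-1-bromo-3-[(tert-butyldiphenylsilyloxy)methyl]-7,11,15-trimethylhexadeca-2,6,10,14-tetraene
Conditions: CBr4, PPh3, CH2Cl2, −20 → 0 °C
Reagents that add atoms: carbon tetrabromide, BrC(Br)(Br)Br
Why: The Appel reaction turns a primary allylic alcohol into the bromide by SN2 displacement under neutral conditions, without allylic transposition or loss of alkene geometry.

**Step 7**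
Reactants: 11 2,2-dimethyl-1,3-dioxan-5-one; 12 RAMP, (R)-1-amino-2-(methoxymethyl)pyrrolidine
Product: 13 RAMP hydrazone of 2,2-dimethyl-1,3-dioxan-5-one
Conditions: cyclohexane, 4 Å MS, 60 °C
Reagents that add atoms: none
Why: Hydrazone formation from a ketone and the 1-aminopyrrolidine auxiliary goes to completion once water is removed and leaves the acetonide intact.

**Step 8**
Reactants: 13 RAMP hydrazone of 2,2-dimethyl-1,3-dioxan-5-one; 10 allylic bromide
Product: 15 (4R)-4-alkylated RAMP hydrazone (alkyl = the C20 allyl group of 10), via lithio azaenolate 14 (not isolated)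
Conditions: t-BuLi, THF, −78 °C; then 10, −100 → −78 °C → rt
Reagents that add atoms: tert-butyllithium, [Li]C(C)(C)C (its lithium stands in 14 only)
Why: In the Enders SAMP/RAMP-hydrazone α-alkylation the chelated lithio azaenolate takes up the primary allylic bromide by SN2 on the face left open by the methoxymethyl arm, which with RAMP should set the dioxane C4 (later C1′) as R.

**Step 9**
Reactants: 15 (4R)-4-alkylated RAMP hydrazone
Product: 16 (4R)-4-{(2E,6E,10E)-3-[(tert-butyldiphenylsilyloxy)methyl]-7,11,15-trimethylhexadeca-2,6,10,14-tetraen-1-yl}-2,2-dimethyl-1,3-dioxan-5-one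
Conditions: sat. aq. oxalic acid, Et2O, rt
Reagents that add atoms: water, O
Why: Two-phase oxalic acid hydrolysis of SAMP/RAMP hydrazones removes the basic auxiliary into the aqueous layer under conditions mild enough to keep the α-stereocentre, the acetonide and the alkenes.

**Step 10**
Reactants: 16 (4R)-4-alkyl-2,2-dimethyl-1,3-dioxan-5-one
Product: 17 (3R,5E,9E,13E)-1,3-dihydroxy-6-[(tert-butyldiphenylsilyloxy)methyl]-10,14,18-trimethylnonadeca-5,9,13,17-tetraen-2-one
Conditions: AcOH/THF/H2O, 40 °C, short contact time; used directly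
Reagents that add atoms: none
Why: Mild aqueous acid hydrolyses the isopropylidene ketal, while the TBDPS ether and the isolated trisubstituted alkenes survive and the absence of base limits enediol formation at C3.

**Step 11**
Reactants: 17 keto diol; 18 (triphenylphosphoranylidene)ketene (Bestmann ylide)
Product: 20 4-{(1R,3E,7E,11E)-1-hydroxy-4-[(tert-butyldiphenylsilyloxy)methyl]-8,12,16-trimethylheptadeca-3,7,11,15-tetraen-1-yl}furan-2(5H)-one, via acyl ylide 19 (not isolated)
Conditions: 18 (1.0 equiv), toluene, 60–70 °C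
Reagents that add atoms: none
Why: The primary C5 hydroxyl of 17 adds across the C=C bond of the cumulated ylide 18 to give the ester-stabilised ylide 19, whose carbanionic C3 attacks the C4 ketone, and the resulting oxaphosphetane collapses to the C3=C4 bond and Ph3P=O. The closest known reaction type is the domino addition–intramolecular Wittig olefination of α-hydroxy ketones with the Bestmann ylide, an established entry to Δα,β-butenolides. The only ring, the furan-2(5H)-one, closes by 5-exo-trig attack on the carbonyl group followed by [2+2] cycloreversion, and the ring enforces the cis geometry of the new alkene. No stereocentre is created, and the existing C1′ centre, which is α to the ketone until the ring closes, should be kept because the medium is neutral, salt-free and holds no base stronger than the stabilised ylide. The step needs O-selectivity (primary C5–OH before secondary C1′–OH), secured by the bulk of the Ph3P-bearing cumulene, one equivalent of 18 and the lowest workable temperature, and it needs carbonyl reactivity, secured because a stabilised ylide olefinates a ketone only when held in a five-membered transition state. The silyl ether and the four trisubstituted alkenes are inert to the reagent.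

**Step 12**
Reactants: 20 silyl-protected hippolide C
Product: 21 hippolide C, 4-[(1R,3E,7E,11E)-1-hydroxy-4-(hydroxymethyl)-8,12,16-trimethylheptadeca-3,7,11,15-tetraen-1-yl]furan-2(5H)-one
Conditions: HF·pyridine, pyridine, THF, 0 °C → rt
Reagents that add atoms: none
Why: Fluoride-driven Si–O cleavage in a buffered, weakly acidic medium generates no alkoxide, so acyl migration within the hydroxy butenolide and alkene isomerisation should not set in.

**Compound list**

1 | but-2-yne-1,4-diol | OCC#CCO | starting material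
2 | 4-(tert-butyldiphenylsilyloxy)but-2-yn-1-ol | OCC#CCO[Si](c1ccccc1)(c1ccccc1)C(C)(C)C | intermediate
3 | sodium cyclic alkenylalanate from 2 and Red-Al | [Na+].COCCO[Al-]1(OCCOC)OCC=C1CO[Si](c1ccccc1)(c1ccccc1)C(C)(C)C | intermediate
4 | (Z)-4-(tert-butyldiphenylsilyloxy)-3-iodobut-2-en-1-ol | OC/C=C(\I)CO[Si](c1ccccc1)(c1ccccc1)C(C)(C)C | intermediate
5 | (2E,6E)-farnesol | CC(C)=CCC/C(C)=C/CC/C(C)=C/CO | starting material
6 | (2E,6E)-farnesal | CC(C)=CCC/C(C)=C/CC/C(C)=C/C=O | intermediate
7 | (3E,7E)-4,8,12-trimethyltrideca-1,3,7,11-tetraene | CC(C)=CCC/C(C)=C/CC/C(C)=C/C=C | intermediate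
8 | B-[(3E,7E)-homofarnesyl]-9-BBN | CC(C)=CCC/C(C)=C/CC/C(C)=C/CCB1C2CCCC1CCC2 | intermediate
9 | (2E,6E,10E)-3-[(tert-butyldiphenylsilyloxy)methyl]-7,11,15-trimethylhexadeca-2,6,10,14-tetraen-1-ol | CC(C)=CCC/C(C)=C/CC/C(C)=C/CC/C(=C\CO)CO[Si](c1ccccc1)(c1ccccc1)C(C)(C)C | intermediate
10 | (2E,6E,10E)-1-bromo-3-[(tert-butyldiphenylsilyloxy)methyl]-7,11,15-trimethylhexadeca-2,6,10,14-tetraene | CC(C)=CCC/C(C)=C/CC/C(C)=C/CC/C(=C\CBr)CO[Si](c1ccccc1)(c1ccccc1)C(C)(C)C | intermediate
11 | 2,2-dimethyl-1,3-dioxan-5-one | CC1(C)OCC(=O)CO1 | starting material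
12 | RAMP, (R)-1-amino-2-(methoxymethyl)pyrrolidine | COC[C@H]1CCCN1N | starting material
13 | RAMP hydrazone of 2,2-dimethyl-1,3-dioxan-5-one | COC[C@H]1CCCN1N=C1COC(C)(C)OC1 | intermediate
14 | lithio azaenolate of 13 | COC[C@H]1CCCN1[N-]C1=COC(C)(C)OC1.[Li+] | intermediate
15 | (4R)-4-alkylated RAMP hydrazone (C=N geometry not specified) | CC(C)=CCC/C(C)=C/CC/C(C)=C/CC/C(=C\C[C@H]1OC(C)(C)OCC1=NN1CCC[C@@H]1COC)CO[Si](c1ccccc1)(c1ccccc1)C(C)(C)C | intermediate
16 | (4R)-4-alkyl-2,2-dimethyl-1,3-dioxan-5-one | CC(C)=CCC/C(C)=C/CC/C(C)=C/CC/C(=C\C[C@H]1OC(C)(C)OCC1=O)CO[Si](c1ccccc1)(c1ccccc1)C(C)(C)C | intermediate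
17 | (3R)-1,3-dihydroxy-2-ketone | CC(C)=CCC/C(C)=C/CC/C(C)=C/CC/C(=C\C[C@@H](O)C(=O)CO)CO[Si](c1ccccc1)(c1ccccc1)C(C)(C)C | intermediate
18 | (triphenylphosphoranylidene)ketene | O=C=C=P(c1ccccc1)(c1ccccc1)c1ccccc1 | starting material
19 | (triphenylphosphoranylidene)acetate of 17 at the primary oxygen | CC(C)=CCC/C(C)=C/CC/C(C)=C/CC/C(=C\C[C@@H](O)C(=O)COC(=O)C=P(c1ccccc1)(c1ccccc1)c1ccccc1)CO[Si](c1ccccc1)(c1ccccc1)C(C)(C)C | intermediate
20 | O-TBDPS hippolide C | CC(C)=CCC/C(C)=C/CC/C(C)=C/CC/C(=C\C[C@@H](O)C1=CC(=O)OC1)CO[Si](c1ccccc1)(c1ccccc1)C(C)(C)C | intermediate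
21 | hippolide C | CC(C)=CCC/C(C)=C/CC/C(C)=C/CC/C(=C\C[C@@H](O)C1=CC(=O)OC1)CO | target

**Step count and risks**

Total step count: 12. Longest linear sequence: 9 steps, from 5 through steps 3, 4, 5, 6, 8, 9, 10, 11 and 12.

Risk 1, step 11. At the temperature the cumulene needs, the secondary hydroxyl may also add, or both hydroxyls may be acylated, and the Wittig closure would then run toward the regioisomeric 5-substituted ring. The fallback sets out from 17 and comes back at 20. The two events are separated, so that the oxygen is chosen in the cold. Carbodiimide acylation with diethylphosphonoacetic acid (DCC, catalytic DMAP, CH2Cl2, −20 °C) should take only the primary hydroxyl and give the phosphonoacetate F1. An intramolecular Horner–Wadsworth–Emmons reaction under Masamune–Roush conditions (LiCl, i-Pr2NEt, MeCN, 0 °C) then closes the same C3=C4 bond to 20.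

Risk 2, step 10. The free α,α′-dihydroxy ketone may tautomerise through its enediol, which would erode the C1′ configuration or shift the ketol, and it may dimerise to hemiketals during hydrolysis and handling. The fallback sets out from 16 and comes back at 20, and it never exposes a free ketol. Salt-free Wittig methylenation of 16 gives the 5-methylene-1,3-dioxane F2. Aqueous acetic acid releases the 2-methylene-1,3-diol F3. Acryloyl chloride with 2,4,6-collidine at −78 °C esterifies the primary allylic hydroxyl to give the acrylate F4. Ring-closing metathesis (Hoveyda–Grubbs second-generation catalyst, toluene, 80 °C) then joins the acrylate and the 1,1-disubstituted alkene to give 20.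

Risk 3, step 5. Hydroboration of the conjugated terminal alkene may not be fully site-selective, with attack in the allylic sense or on trisubstituted alkenes. Transmetalation of the alkylborane may also be slow enough for protodeboronation to compete. The fallback sets out from 7 and comes back at 9. The bulkier disiamylborane gives the trialkylborane F5, and NaOH/H2O2 oxidation gives (3E,7E)-homofarnesol F6, which can be purified. Iodination (I2, PPh3, imidazole) gives homofarnesyl iodide F7. Zinc insertion (Zn, LiCl, THF) gives homofarnesylzinc iodide F8. Negishi coupling of an excess of F8 with 4 (PdCl2(dppf), THF, rt) then delivers 9 with retention of the alkene geometry.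

**Further compounds**

F1 | step 11 | diethylphosphonoacetate of 17 at the primary oxygen | CC(C)=CCC/C(C)=C/CC/C(C)=C/CC/C(=C\C[C@@H](O)C(=O)COC(=O)CP(=O)(OCC)OCC)CO[Si](c1ccccc1)(c1ccccc1)C(C)(C)C
F2 | step 10 | (4R)-4-alkyl-2,2-dimethyl-5-methylene-1,3-dioxane | CC(C)=CCC/C(C)=C/CC/C(C)=C/CC/C(=C\C[C@H]1OC(C)(C)OCC1=C)CO[Si](c1ccccc1)(c1ccccc1)C(C)(C)C
F3 | step 10 | (3R)-2-methylene-1,3-diol | CC(C)=CCC/C(C)=C/CC/C(C)=C/CC/C(=C\C[C@@H](O)C(=C)CO)CO[Si](c1ccccc1)(c1ccccc1)C(C)(C)C
F4 | step 10 | primary acrylate of F3 | CC(C)=CCC/C(C)=C/CC/C(C)=C/CC/C(=C\C[C@@H](O)C(=C)COC(=O)C=C)CO[Si](c1ccccc1)(c1ccccc1)C(C)(C)C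
F5 | step 5 | (3E,7E)-homofarnesyl-bis(3-methylbutan-2-yl)borane | CC(C)=CCC/C(C)=C/CC/C(C)=C/CCB(C(C)C(C)C)C(C)C(C)C
F6 | step 5 | (3E,7E)-homofarnesol | CC(C)=CCC/C(C)=C/CC/C(C)=C/CCO
F7 | step 5 | (3E,7E)-homofarnesyl iodide | CC(C)=CCC/C(C)=C/CC/C(C)=C/CCI
F8 | step 5 | (3E,7E)-homofarnesylzinc iodide | CC(C)=CCC/C(C)=C/CC/C(C)=C/CC[Zn]I
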